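19.7 h was the apparent pseudo-first-order half-life of the electrophile between the last two readings of the red run. I called it the tail half-life and counted the flask's 40 h in it.

- red: electrophile 5 mM; nucleophile 12 mM; free base 3 mM; protic impurity 5 mM; run made earlier
- flask: electrophile 10 mM; nucleophile 12.0 mM; free base 3.00 mM; protic impurity 5.00 mM; time 40 h

red run (percent of the electrophile charged)

| time / h | electrophile / % | product / % |
|---|---|---|
| 1.50 | 87.9 | 12.2 |
| 4.00 | 75.6 | 24.6 |
| 8.00 | 62.5 | 37.4 |
| 12.0 | 54.3 | 45.4 |

(each reading ± 0.3 percentage points)

- the species that holds most of what was charged as electrophile, at 40 h (electrophile / product)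
- the largest share itself, whichever of these holds it, in percent of the electrophile charged

Up to the first reading of the red run the half-life had been 8.06 h, shorter than the tail value, so the fractional loss slowed in that run. Held for the whole time, that early value gave a loose floor for the flask of 3.21% electrophile.

The flask held twice the electrophile of the red run with the same other charges. So by 12.0 h I expected it to hold at least that run's product, 2.27 mM. Over the remaining time I let the electrophile fall no faster than the tail half-life:

ceiling for electrophile: 77.3%

half-lives allowed after 12.0 h: 1.42

floor for electrophile: 28.9%

The forecast said electrophile, at 69%, inside my bracket, on the ground “Product therefore stalls near 3 mM”.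

The flask gave electrophile as the largest share, 54.4%, also inside the bracket and 15 percentage points below the forecast. Its product reached 4.56 mM, above the 3.00 mM of free base charged, with 27% of that base still free.

    electrophile + nucleophile → acid set free + product (k = 11.9 M⁻¹ h⁻¹)
    nucleophile + acid set free ⇌ protonated nucleophile, settled at all times (K = 12700 M⁻¹)
    acid set free + free base ⇌ salt of the base (K = 1.70 × 10⁵ M⁻¹, k = 138 M⁻¹ h⁻¹)
    nucleophile + protic impurity → quenched reagent (k = 359 M⁻¹ h⁻¹)

Counted in half-lives, the flask went through 0.878 of them in 40 h, each of 45.6 h on average, longer than the tail half-life of 19.7 h. The neighbouring flask with 20 mM of nucleophile, read at the same time, kept 20.5% electrophile. That is 2.29 half-lives of 17.5 h each on average, shorter than the tail half-life, and its product stood at 79.5%.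

The numbers in the tables were generated by integration for substances that don't exist, and the scatter is random.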